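# Total synthesis proposal: confluentic acid (21)

## Analysis of the target

Confluentic acid (21) is a para-depside. Two benzene rings, A and B, are joined only by the aryl ester C7(=O)–O–C4', there is no other ring, and there is no stereocenter to control. Ring A (C1–C6) carries the ester carbonyl C7 on C1, a chelated free OH on C2, OMe on C4 and the 2-oxoheptyl chain C1''–C7'' (ketone at C2'') on C6. Ring B (C1'–C6') carries the free CO2H on C1', OMe on C2', the depside oxygen on C4' and n-pentyl on C6'.

The plan rests on the path C7–C1–C2–C3–C4–C5–C6–C1''–C2''. Every second carbon on it (C7, C2, C4, C6, C2'') is or was a carbonyl carbon, so ring A with its side chain is a 3,5,7,9-tetraoxotetradecanoyl chain, folded by the single bond C1–C6 and unloaded onto the C4' phenol of ring B.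

The hardest bond by classical means is C7–O. C7 sits between two ortho substituents, and the C2'' enol oxygen can reach C7 through a six-membered transition state, so any activated form of the ring A acid can collapse by enol lactonisation (isocoumarin formation) and expel ring B, and so can the aryl ester of the target itself under base, strong acid or heat. A C2'' alcohol would lactonise in the same way even faster, which rules out the alcohol oxidation level as a mask.

The two rings have opposite O-methylation patterns (A: para OMe, ortho OH; B: ortho OMe, para O-acyl). The ortho OMe of ring B is the chelated, less reactive oxygen of a resorcylate, which classical routes reach only through protecting-group detours. The electron-rich, doubly ortho-substituted acid at C1' is prone to protodecarboxylation and must be released last under neutral conditions.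

## Retrosynthetic reasoning

**21 ⇒ 20.** The O–CH2Ph bond of a benzyl ester at C1' is cut. Hydrogenolysis is neutral, so the free acid appears only in the last flask. It never meets acid or base that could decarboxylate it or trigger enol lactonisation at C7. The forward step only has to leave the aryl ester and the non-conjugated C2'' ketone untouched.

**20 ⇒ 19.** The C2'' ketone is traced back to a cyclic ketal. The mask is needed twice. In the open chain it removes C2'' from the set of carbonyl groups that can take part in folding. Under the base of the methylation step it prevents a C1''/C2'' enolate from attacking C7. The forward step is a mild hydrolysis at room temperature.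

**19 ⇒ 18.** The O–CH3 bond at C4 is cut. The ring construction delivers C2–OH chelated to C7=O and C4–OH free, so the two hydroxyl groups are differentiated without any protecting group. The forward step has to methylate only the more acidic, unchelated oxygen.

**18 ⇒ 7 + 15 (key disconnection).** Two bonds are cut at once: the depside bond C7–O(C4') and the ring bond C1–C6.
- Ring A disappears and leaves the open-chain diketo-dioxinone 7. Its dioxinone masks C7/C2, C4 and C6 are free ketones, and C2'' is a ketal.
- In the forward direction, thermolysis of 7 gives acylketene 16. Phenol 15 adds to it to give triketo ester 17, and an aldol closure with aromatisation gives 18 in the same pot.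
- The ester is therefore formed on an unhindered sp carbon before its ortho neighbours exist, and the ring A acid with its tendency to self-lactonise never exists.
- No hydroxyl of ring A needs protection.
- Cutting only C7–O would keep all of these problems. Cutting only ring bonds would leave the esterification as a separate task.

**7 ⇒ 6 + 3.** The bond C5–C6 is cut. The terminal carbon of the dianion of keto-dioxinone 6 acylates the N-methoxy-N-methylamide 3. The chelated tetrahedral intermediate releases the acidic product only on quenching, so one equivalent of dianion suffices.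

**6 ⇒ 4 + 5.** The bond C3–C4 is cut by a vinylogous acylation of the dienolate of 4 with 5. Both are bulk chemicals, and 4 brings C7, C1, C2 and C3 in masked form.

**3 ⇒ 2 ⇒ 1.** The amide C–N bond and the ketal C–O bonds are cut. β-Keto ester 1 already holds C6, C1'', C2'' and the pentyl tail in the right order, so no C–C bond has to be made for the side chain.

**15 ⇒ 9 + 12.** Ring B is cut at C1'–C2' and C5'–C6' by a Diels–Alder reaction with aromatisation.
- The polarity of diene 12 places its ketene acetal carbon next to the ester-bearing alkyne carbon of 9.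
- The ring construction itself thus writes OMe on C2', a free OH on C4' and pentyl on C6'.
- This avoids selective methylation of the chelated hydroxyl of a preformed resorcylate.

**12 ⇒ 11 ⇒ 10 + 5, and 9 ⇒ 8.** The O–Si bond and the C3'–C4' bond are cut for the diene, which comes from acylation of ketene acetal 10 with 5. The benzyl C–O bond is cut for the ynoate. Compound 5 therefore supplies C4–C5 of ring A and C4'–C5' of ring B.

## Alternatives that were turned down

**Alternative 1:** This is the textbook route, which cuts only C7–O. The forward key step is esterification of the preformed acid 2-(benzyloxy)-4-methoxy-6-(2-oxoheptyl)benzoic acid A1 with phenol 15, using a carbodiimide or trifluoroacetic anhydride. This gives the dibenzyl depside A3, and double hydrogenolysis then gives 21. It was turned down for three reasons.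
- A1 needs its own long aromatic sequence. It is reached by hydroxide opening of 8-(benzyloxy)-6-methoxy-3-pentylisocoumarin A2, which in turn needs ring functionalisation, selective methylation and benzylation.
- Activation of A1 puts a leaving group on a doubly ortho-flanked carbonyl that the external phenol reaches slowly. The internal C2'' enol oxygen reaches it through a six-membered transition state, so A1 tends to fall back to A2.
- The C2 hydroxyl has to be protected and deprotected.

**Alternative 2:** Ring A is cut at C1–C2 and C5–C6, with the ester already in place. The forward key step is a thermal Diels–Alder reaction of the aryl ynoate benzyl 2-methoxy-6-pentyl-4-{[4-(2-pentyl-1,3-dioxolan-2-yl)but-2-ynoyl]oxy}benzoate A4 with 1,3-dimethoxy-1-(trimethylsilyloxy)buta-1,3-diene A5, which would give 19 directly. It was turned down for four reasons.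
- The ester bond still needs a separate coupling, so the key step builds less.
- The ynoic acid part of A4 costs more steps than 7. Its propargylic CH2 lies between an ynoate and a ketal, so traces of base can isomerise it to the allenoate and open the ketal.
- The β-carbon of A4, where bond formation is most advanced in the asynchronous transition state, carries a neopentyl-type substituent. Temperatures would be needed at which A4 and A5 degrade.
- The mixed ketene acetal carbon of A5 can lose either of its two oxygen substituents on aromatisation, which blurs the OH/OMe pattern at C2.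

**Alternative 3:** The two neighbouring bonds C1–C7 and C6–C1'' are cut by aryne acyl-alkylation. In the forward key step, fluoride generates the 3-benzyloxy-5-methoxyaryne from 3-(benzyloxy)-5-methoxy-2-(trimethylsilyl)phenyl triflate A6. The aryne then inserts into the β-keto ester benzyl 2-methoxy-4-[(3-oxooctanoyl)oxy]-6-pentylbenzoate A7.
- The side on which each part adds is right. The enolate carbon adds at C6, distal to the C2 alkoxy group, and leaves the aryl anion at C1.
- The anion then closes the four-membered ring on the more electrophilic ketone carbonyl, not on the ester.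
- Fragmentation therefore gives the constitutional isomer A8, with hexanoyl on C1 and CH2CO2Ar on C6.
- Attack on the aryl ester, if it occurred, would expel the phenoxide rather than cleave the C–C bond.
- The disconnection thus gives the wrong connectivity by mechanism, and A6 is itself a multi-step compound.

Key step: step 9

Assumption: the target has no stereocenter and no double-bond geometry, so the SMILES strings carry no stereo descriptors. Enolisable polycarbonyl compounds are drawn in their keto forms.

## Route

Step 1
Reactants: 1 ethyl 3-oxooctanoate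
Product: 2 ethyl 2-(2-pentyl-1,3-dioxolan-2-yl)acetate
Conditions: HOCH2CH2OH (3 equiv), p-TsOH·H2O (5 mol %), PhMe, reflux, azeotropic removal of water
Reagents that add atoms: ethylene glycol, OCCO
Why: Acid-catalysed ketalisation driven by removal of water, routine for β-keto esters; only the ketone reacts. The ketal is the mask that later blocks the extra folding modes and the enol lactonisation at C7.

Step 2
Reactants: 2 ethyl 2-(2-pentyl-1,3-dioxolan-2-yl)acetate
Product: 3 N-methoxy-N-methyl-2-(2-pentyl-1,3-dioxolan-2-yl)acetamide
Conditions: MeNH(OMe)·HCl (1.5 equiv), i-PrMgCl (3.0 equiv), THF, −20 to 0 °C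
Reagents that add atoms: N,O-dimethylhydroxylamine hydrochloride, CNOC.Cl
Why: Aminolysis of the ester by the chloromagnesium amide formed in situ gives the N-methoxy-N-methylamide; the ketal is inert to this basic medium at low temperature.

Step 3
Reactants: 4 2,2,6-trimethyl-4H-1,3-dioxin-4-one; 5 acetyl chloride
Product: 6 2,2-dimethyl-6-(2-oxopropyl)-4H-1,3-dioxin-4-one
Conditions: LiN(SiMe3)2 (1.0 equiv to 4), THF, −78 °C; 5 (0.5 equiv), −78 to −20 °C; aq NH4Cl
Reagents that add atoms: none
Why: Vinylogous (γ-selective) C-acylation of the lithium dienolate of 4 with an acid chloride, forming the future C3–C4 bond. Half an equivalent of 5 is used because 6 is more acidic than 4 and consumes a second equivalent of dienolate by proton transfer.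

Step 4
Reactants: 6 2,2-dimethyl-6-(2-oxopropyl)-4H-1,3-dioxin-4-one; 3 N-methoxy-N-methyl-2-(2-pentyl-1,3-dioxolan-2-yl)acetamide
Product: 7 6-[2,4-dioxo-5-(2-pentyl-1,3-dioxolan-2-yl)pentyl]-2,2-dimethyl-4H-1,3-dioxin-4-one
Conditions: LiN(i-Pr)2 (2.2 equiv), THF, −78 to −40 °C; 3 (0.9 equiv), −78 to −10 °C; aq NH4Cl, 0 °C; short filtration only
Reagents that add atoms: none
Why: Claisen-type acylation of a 1,3-dicarbonyl dianion, which reacts at its more basic terminal carbon (future C5) and forms the C5–C6 bond. The chelated tetrahedral adduct of the N-methoxy-N-methylamide holds the product back until the quench, so neither over-addition nor quenching of the dianion by the product takes place.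

Step 5
Reactants: 8 oct-2-ynoic acid
Product: 9 benzyl oct-2-ynoate
Conditions: BnBr (1.1 equiv), K2CO3 (1.2 equiv), DMF, 20 °C
Reagents that add atoms: benzyl bromide, BrCc1ccccc1
Why: SN2 O-alkylation of the carboxylate; a carbonate base at room temperature does not isomerise the 2-ynoate to the allenoate.

Step 6
Reactants: 10 1,1-dimethoxyethene; 5 acetyl chloride
Product: 11 4,4-dimethoxybut-3-en-2-one
Conditions: Et3N (1.2 equiv), Et2O, 0 to 20 °C
Reagents that add atoms: none
Why: C-acylation of an electron-rich ketene acetal at its β-carbon by an acid chloride; the amine takes up HCl. The product is a stabilised push–pull alkene that does not react a second time.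

Step 7
Reactants: 11 4,4-dimethoxybut-3-en-2-one
Product: 12 1,1-dimethoxy-3-(trimethylsilyloxy)buta-1,3-diene
Conditions: Me3SiOTf (1.1 equiv), Et3N (1.5 equiv), Et2O, 0 °C; pentane extraction, used at once
Reagents that add atoms: trimethylsilyl trifluoromethanesulfonate, C[Si](C)(C)OS(=O)(=O)C(F)(F)F
Why: Soft enolisation and O-silylation of a methyl ketone; the CH3 group is the only enolisable position, so a single 2-silyloxydiene forms.

Step 8
Reactants: 9 benzyl oct-2-ynoate; 12 1,1-dimethoxy-3-(trimethylsilyloxy)buta-1,3-diene
Product: 15 benzyl 4-hydroxy-2-methoxy-6-pentylbenzoate, via cyclohexadiene cycloadduct 13 (not isolated), via aryl trimethylsilyl ether 14 (not isolated)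
Conditions: 12 (2.5 equiv), xylene, 135 °C, sealed tube; then 0.5 M HCl, THF, 20 °C
Reagents that add atoms: none
Why: Normal-electron-demand Diels–Alder reaction of a 1,1-dialkoxy-3-silyloxydiene with an acetylenic ester, followed by aromatisation. The nucleophilic terminus C4 of 12 bonds to the pentyl-bearing β-carbon of 9 and the ketene acetal carbon C1 to the α-carbon, so after loss of one methoxy group as methanol the remaining OMe stands ortho to the ester (C2') and the silyloxy group para to it (C4'). Dilute acid cleaves the aryl silyl ether and leaves the benzyl ester.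

Step 9
Reactants: 7 6-[2,4-dioxo-5-(2-pentyl-1,3-dioxolan-2-yl)pentyl]-2,2-dimethyl-4H-1,3-dioxin-4-one; 15 benzyl 4-hydroxy-2-methoxy-6-pentylbenzoate
Product: 18 benzyl 4-({2,4-dihydroxy-6-[(2-pentyl-1,3-dioxolan-2-yl)methyl]benzoyl}oxy)-2-methoxy-6-pentylbenzoate, via acylketene 16 (not isolated), via triketo aryl ester 17 (not isolated)
Conditions: 15 (1.0 equiv), PhMe (0.3 M), 110 °C, slow addition of 7 (1.3 equiv) in PhMe, N2 sweep; cool to 20 °C, Et3N (1.0 equiv), CH2Cl2, 20 °C; aq citric acid wash
Reagents that add atoms: none
Why: Proposed new method: the cascade of dioxinone thermolysis, ketene capture and aldol aromatisation is established with aliphatic alcohols as trapping partners, and the simple 6-methyl dioxinone is known to acetoacetylate phenols, but capture of a diketo-acylketene by a phenol followed by folding of an aryl triketo ester has no direct counterpart, so the step is put forward as an extension of these two closest reaction types. At 110 °C 7 undergoes a retro-(4+2) fragmentation that expels acetone and gives acylketene 16, whose unhindered ketene carbon (future C7) adds the only free O–H of 15 (C4'–OH) through a six-centre hydrogen-bonded transition state, so the depside bond C7–O forms without a coupling reagent and before C7 has any ortho neighbour. In 17 the doubly activated CH2 between ester and ketone (future C1) is deprotonated by Et3N and attacks the ketone five atoms away (future C6) in a 6-(enolendo)-exo-trig aldol closure; E1cB loss of one water and two enolisations then make ring A aromatic and the sequence irreversible. The folding mode is fixed by the substrate: with C2'' held as a ketal the closure C3 onto C2'' is barred and the closure C1'' onto C2 would need a singly activated, neopentyl-type nucleophile, so only the Claisen closure C5 onto C7 and O-lactonisation onto C7 remain as competitors. Both competitors require attack on the ester carbonyl, which is less electrophilic than the C6 ketone, and a mild amine base in an aprotic solvent is the regime in which triketo esters take the aldol path. Slow addition of 7 to a concentrated solution of 15 keeps the phenol in excess over 16 and so favours intermolecular capture over capture by an enol oxygen of the chain itself. No stereocenter is formed. The product emerges with C2–OH chelated and C4–OH free, which prepares the selective methylation of step 10.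

Step 10
Reactants: 18 benzyl 4-({2,4-dihydroxy-6-[(2-pentyl-1,3-dioxolan-2-yl)methyl]benzoyl}oxy)-2-methoxy-6-pentylbenzoate
Product: 19 benzyl 4-({2-hydroxy-4-methoxy-6-[(2-pentyl-1,3-dioxolan-2-yl)methyl]benzoyl}oxy)-2-methoxy-6-pentylbenzoate
Conditions: MeI (1.1 equiv), K2CO3 (1.1 equiv), acetone, 20 °C
Reagents that add atoms: iodomethane, CI
Why: Williamson O-methylation of the more acidic, unchelated C4–OH; C2–OH is tied up in a hydrogen bond to C7=O and stays free, as is general for 2,4-dihydroxybenzoates. With C2'' still a ketal the carbonate base cannot generate an enolate that would attack C7.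

Step 11
Reactants: 19 benzyl 4-({2-hydroxy-4-methoxy-6-[(2-pentyl-1,3-dioxolan-2-yl)methyl]benzoyl}oxy)-2-methoxy-6-pentylbenzoate
Product: 20 benzyl 4-{[2-hydroxy-4-methoxy-6-(2-oxoheptyl)benzoyl]oxy}-2-methoxy-6-pentylbenzoate
Conditions: 1 M aq HCl/THF (1:4), 20 °C
Reagents that add atoms: water, O
Why: Specific-acid-catalysed hydrolysis of a dialkyl ketal through the oxocarbenium ion; both esters and the phenol are inert to dilute acid at room temperature, where enol lactonisation onto C7 should be slow.

Step 12
Reactants: 20 benzyl 4-{[2-hydroxy-4-methoxy-6-(2-oxoheptyl)benzoyl]oxy}-2-methoxy-6-pentylbenzoate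
Product: 21 confluentic acid
Conditions: H2 (1 atm), Pd/C (10 wt %), EtOAc, 20 °C
Reagents that add atoms: none
Why: Hydrogenolysis of the benzyl ester under neutral conditions; the aryl ester, the non-conjugated ketone and both arenes are not reduced, and the sensitive acid is released without acid, base or heat.

## Compound list

1 | ethyl 3-oxooctanoate | CCCCCC(=O)CC(=O)OCC | starting material
2 | ethyl 2-(2-pentyl-1,3-dioxolan-2-yl)acetate | CCCCCC1(CC(=O)OCC)OCCO1 | intermediate
3 | N-methoxy-N-methyl-2-(2-pentyl-1,3-dioxolan-2-yl)acetamide | CCCCCC1(CC(=O)N(C)OC)OCCO1 | intermediate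
4 | 2,2,6-trimethyl-4H-1,3-dioxin-4-one | CC1=CC(=O)OC(C)(C)O1 | starting material
5 | acetyl chloride | CC(=O)Cl | starting material
6 | 2,2-dimethyl-6-(2-oxopropyl)-4H-1,3-dioxin-4-one | CC(=O)CC1=CC(=O)OC(C)(C)O1 | intermediate
7 | 6-[2,4-dioxo-5-(2-pentyl-1,3-dioxolan-2-yl)pentyl]-2,2-dimethyl-4H-1,3-dioxin-4-one | CCCCCC1(CC(=O)CC(=O)CC2=CC(=O)OC(C)(C)O2)OCCO1 | intermediate
8 | oct-2-ynoic acid | CCCCCC#CC(=O)O | starting material
9 | benzyl oct-2-ynoate | CCCCCC#CC(=O)OCc1ccccc1 | intermediate
10 | 1,1-dimethoxyethene | C=C(OC)OC | starting material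
11 | 4,4-dimethoxybut-3-en-2-one | CC(=O)C=C(OC)OC | intermediate
12 | 1,1-dimethoxy-3-(trimethylsilyloxy)buta-1,3-diene | C=C(O[Si](C)(C)C)C=C(OC)OC | intermediate
13 | benzyl 6,6-dimethoxy-2-pentyl-4-(trimethylsilyloxy)cyclohexa-1,4-diene-1-carboxylate | CCCCCC1=C(C(=O)OCc2ccccc2)C(OC)(OC)C=C(O[Si](C)(C)C)C1 | intermediate
14 | benzyl 2-methoxy-6-pentyl-4-(trimethylsilyloxy)benzoate | CCCCCc1cc(O[Si](C)(C)C)cc(OC)c1C(=O)OCc1ccccc1 | intermediate
15 | benzyl 4-hydroxy-2-methoxy-6-pentylbenzoate | CCCCCc1cc(O)cc(OC)c1C(=O)OCc1ccccc1 | intermediate
16 | 8-(2-pentyl-1,3-dioxolan-2-yl)oct-1-ene-1,3,5,7-tetraone (acylketene) | CCCCCC1(CC(=O)CC(=O)CC(=O)C=C=O)OCCO1 | intermediate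
17 | benzyl 2-methoxy-6-pentyl-4-{[3,5,7-trioxo-8-(2-pentyl-1,3-dioxolan-2-yl)octanoyl]oxy}benzoate | CCCCCC1(CC(=O)CC(=O)CC(=O)CC(=O)Oc2cc(CCCCC)c(C(=O)OCc3ccccc3)c(OC)c2)OCCO1 | intermediate
18 | benzyl 4-({2,4-dihydroxy-6-[(2-pentyl-1,3-dioxolan-2-yl)methyl]benzoyl}oxy)-2-methoxy-6-pentylbenzoate | CCCCCC1(Cc2cc(O)cc(O)c2C(=O)Oc2cc(CCCCC)c(C(=O)OCc3ccccc3)c(OC)c2)OCCO1 | intermediate
19 | benzyl 4-({2-hydroxy-4-methoxy-6-[(2-pentyl-1,3-dioxolan-2-yl)methyl]benzoyl}oxy)-2-methoxy-6-pentylbenzoate | CCCCCC1(Cc2cc(OC)cc(O)c2C(=O)Oc2cc(CCCCC)c(C(=O)OCc3ccccc3)c(OC)c2)OCCO1 | intermediate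
20 | benzyl 4-{[2-hydroxy-4-methoxy-6-(2-oxoheptyl)benzoyl]oxy}-2-methoxy-6-pentylbenzoate | CCCCCC(=O)Cc1cc(OC)cc(O)c1C(=O)Oc1cc(CCCCC)c(C(=O)OCc2ccccc2)c(OC)c1 | intermediate
21 | confluentic acid, 4-{[2-hydroxy-4-methoxy-6-(2-oxoheptyl)benzoyl]oxy}-2-methoxy-6-pentylbenzoic acid | CCCCCC(=O)Cc1cc(OC)cc(O)c1C(=O)Oc1cc(CCCCC)c(C(=O)O)c(OC)c1 | target

## Step count and risk

Total step count: 12.

Longest linear sequence: 7 steps (steps 6, 7, 8, 9, 10, 11, 12). The branch through steps 1, 2, 4, 9, 10, 11, 12 is equally long.

**Step 9 (key step, carries the label).**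
- Before capture, the acylketene can be taken by an enol oxygen of its own chain. The electron-poor phenol 15 is a weaker nucleophile than the alcohols for which the cascade is established, so this intramolecular capture may outrun it.
- After capture, the open-chain aryl ester can lose ring B again. The routes are O-lactonisation, Claisen closure C5 onto C7, or base-induced E1cB reversion to the ketene, since the aryloxide is a better leaving group than an alkoxide.
- Fallback (known chemistry only): it sets out from 7. Et3N in CH2Cl2 folds the dioxinone itself to 7-hydroxy-2,2-dimethyl-5-[(2-pentyl-1,3-dioxolan-2-yl)methyl]-4H-1,3-benzodioxin-4-one F1.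
- MeI/K2CO3 in acetone then methylates its only free hydroxyl to the 7-methoxy compound F2.
- Irradiation of F2 (300 nm, CH2Cl2, 20 °C) in the presence of 15 generates the quinoketene, which acylates the phenol. This photochemical acylation is an established entry to depsides with a free ortho hydroxyl.
- The fallback comes back to the route at 19. It costs one step more than steps 9 and 10 together.

**Step 4.**
- The dianion may act as a base toward 3. Deprotonation next to the amide carbonyl would be followed by β-elimination that opens the dioxolane.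
- The product may also start to fold to the arene during work-up or on silica.
- Fallback: it replaces the dianion by soft enolisation and a decarboxylative unmasking, sets out from 4 and 2, and bypasses 6.
- The dienolate of 4 (LiN(SiMe3)2, THF, −78 °C) is acylated with allyl 3-chloro-3-oxopropanoate to give allyl 4-(2,2-dimethyl-4-oxo-4H-1,3-dioxin-6-yl)-3-oxobutanoate F3.
- Compound 2 is saponified (LiOH, THF/H2O) to 2-(2-pentyl-1,3-dioxolan-2-yl)acetic acid F4. This is converted under neutral conditions with 1-chloro-N,N,2-trimethylprop-1-en-1-amine into 2-(2-pentyl-1,3-dioxolan-2-yl)acetyl chloride F5.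
- MgCl2/pyridine-mediated C-acylation of F3 with F5 gives allyl 2-[(2,2-dimethyl-4-oxo-4H-1,3-dioxin-6-yl)acetyl]-3-oxo-4-(2-pentyl-1,3-dioxolan-2-yl)butanoate F6.
- Pd(PPh3)4 with morpholine removes the allyl ester with loss of CO2, and the fallback comes back at 7.

**Step 8.**
- The β-alkyl ynoate is a sluggish dienophile. Thermal decay or adventitious hydrolysis of the ketene acetal diene may outrun the cycloaddition, and loss of methanol from the adduct may be incomplete.
- Fallback: the ring is closed at the aldehyde oxidation level, where the dienophile has a lower LUMO, and the carboxyl level is adjusted afterwards.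
- It sets out from 12, which is combined with commercial oct-2-ynal (PhMe, 70 °C; then dilute HCl) to give 4-hydroxy-2-methoxy-6-pentylbenzaldehyde F7.
- Pinnick oxidation (NaClO2, NaH2PO4, 2-methylbut-2-ene, t-BuOH/H2O) gives 4-hydroxy-2-methoxy-6-pentylbenzoic acid F8.
- Selective carboxylate alkylation (BnBr, KHCO3, DMF) comes back at 15.

**Step 11.**
- The freed ketone may enolise under acid and attack C7 through its enol oxygen with loss of ring B.
- Alternatively, the flanked ketal may hydrolyse too slowly at a temperature that the depside tolerates.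
- Fallback: the mode of unmasking changes from acid hydrolysis to neutral hydrogenolysis.
- It sets out from 1, which is ketalised with 1,2-benzenedimethanol (p-TsOH·H2O, PhMe, azeotropic removal of water) to ethyl 2-(3-pentyl-1,5-dihydro-2,4-benzodioxepin-3-yl)acetate F9.
- The operations of steps 2, 4, 9 and 10 then lead through the N-methoxy-N-methylamide F10, the diketo-dioxinone F11 and the dihydroxy depside F12 to the 4-O-methyl depside F13.
- H2 over Pd/C in EtOAc cleaves a benzylic C–O bond of the ketal, whose hemiketal collapses to the ketone, together with the benzyl ester in one neutral operation.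
- The fallback comes back at 21 and saves one step. It is not the first choice because closing the seven-membered ketal on a β-keto ester is less certain than making the dioxolane.

## Further compounds

F1 | step 9 | 7-hydroxy-2,2-dimethyl-5-[(2-pentyl-1,3-dioxolan-2-yl)methyl]-4H-1,3-benzodioxin-4-one | CCCCCC1(Cc2cc(O)cc3OC(C)(C)OC(=O)c23)OCCO1
F2 | step 9 | 7-methoxy-2,2-dimethyl-5-[(2-pentyl-1,3-dioxolan-2-yl)methyl]-4H-1,3-benzodioxin-4-one | CCCCCC1(Cc2cc(OC)cc3OC(C)(C)OC(=O)c23)OCCO1
F3 | step 4 | allyl 4-(2,2-dimethyl-4-oxo-4H-1,3-dioxin-6-yl)-3-oxobutanoate | C=CCOC(=O)CC(=O)CC1=CC(=O)OC(C)(C)O1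
F4 | step 4 | 2-(2-pentyl-1,3-dioxolan-2-yl)acetic acid | CCCCCC1(CC(=O)O)OCCO1
F5 | step 4 | 2-(2-pentyl-1,3-dioxolan-2-yl)acetyl chloride | CCCCCC1(CC(=O)Cl)OCCO1
F6 | step 4 | allyl 2-[(2,2-dimethyl-4-oxo-4H-1,3-dioxin-6-yl)acetyl]-3-oxo-4-(2-pentyl-1,3-dioxolan-2-yl)butanoate (racemic, largely enolised) | C=CCOC(=O)C(C(=O)CC1=CC(=O)OC(C)(C)O1)C(=O)CC1(CCCCC)OCCO1
F7 | step 8 | 4-hydroxy-2-methoxy-6-pentylbenzaldehyde | CCCCCc1cc(O)cc(OC)c1C=O
F8 | step 8 | 4-hydroxy-2-methoxy-6-pentylbenzoic acid | CCCCCc1cc(O)cc(OC)c1C(=O)O
F9 | step 11 | ethyl 2-(3-pentyl-1,5-dihydro-2,4-benzodioxepin-3-yl)acetate | CCCCCC1(CC(=O)OCC)OCc2ccccc2CO1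
F10 | step 11 | N-methoxy-N-methyl-2-(3-pentyl-1,5-dihydro-2,4-benzodioxepin-3-yl)acetamide | CCCCCC1(CC(=O)N(C)OC)OCc2ccccc2CO1
F11 | step 11 | 6-[2,4-dioxo-5-(3-pentyl-1,5-dihydro-2,4-benzodioxepin-3-yl)pentyl]-2,2-dimethyl-4H-1,3-dioxin-4-one | CCCCCC1(CC(=O)CC(=O)CC2=CC(=O)OC(C)(C)O2)OCc2ccccc2CO1
F12 | step 11 | benzyl 4-({2,4-dihydroxy-6-[(3-pentyl-1,5-dihydro-2,4-benzodioxepin-3-yl)methyl]benzoyl}oxy)-2-methoxy-6-pentylbenzoate | CCCCCC1(Cc2cc(O)cc(O)c2C(=O)Oc2cc(CCCCC)c(C(=O)OCc3ccccc3)c(OC)c2)OCc2ccccc2CO1
F13 | step 11 | benzyl 4-({2-hydroxy-4-methoxy-6-[(3-pentyl-1,5-dihydro-2,4-benzodioxepin-3-yl)methyl]benzoyl}oxy)-2-methoxy-6-pentylbenzoate | CCCCCC1(Cc2cc(OC)cc(O)c2C(=O)Oc2cc(CCCCC)c(C(=O)OCc3ccccc3)c(OC)c2)OCc2ccccc2CO1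
A1 | alternative 1 | 2-(benzyloxy)-4-methoxy-6-(2-oxoheptyl)benzoic acid | CCCCCC(=O)Cc1cc(OC)cc(OCc2ccccc2)c1C(=O)O
A2 | alternative 1 | 8-(benzyloxy)-6-methoxy-3-pentyl-1H-isochromen-1-one | CCCCCC1=Cc2cc(OC)cc(OCc3ccccc3)c2C(=O)O1
A3 | alternative 1 | benzyl 4-{[2-(benzyloxy)-4-methoxy-6-(2-oxoheptyl)benzoyl]oxy}-2-methoxy-6-pentylbenzoate | CCCCCC(=O)Cc1cc(OC)cc(OCc2ccccc2)c1C(=O)Oc1cc(CCCCC)c(C(=O)OCc2ccccc2)c(OC)c1
A4 | alternative 2 | benzyl 2-methoxy-6-pentyl-4-{[4-(2-pentyl-1,3-dioxolan-2-yl)but-2-ynoyl]oxy}benzoate | CCCCCC1(CC#CC(=O)Oc2cc(CCCCC)c(C(=O)OCc3ccccc3)c(OC)c2)OCCO1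
A5 | alternative 2 | 1,3-dimethoxy-1-(trimethylsilyloxy)buta-1,3-diene | C=C(OC)C=C(OC)O[Si](C)(C)C
A6 | alternative 3 | 3-(benzyloxy)-5-methoxy-2-(trimethylsilyl)phenyl trifluoromethanesulfonate | COc1cc(OCc2ccccc2)c([Si](C)(C)C)c(OS(=O)(=O)C(F)(F)F)c1
A7 | alternative 3 | benzyl 2-methoxy-4-[(3-oxooctanoyl)oxy]-6-pentylbenzoate | CCCCCC(=O)CC(=O)Oc1cc(CCCCC)c(C(=O)OCc2ccccc2)c(OC)c1
A8 | alternative 3 | benzyl 4-({[3-(benzyloxy)-2-hexanoyl-5-methoxyphenyl]acetyl}oxy)-2-methoxy-6-pentylbenzoate | CCCCCC(=O)c1c(OCc2ccccc2)cc(OC)cc1CC(=O)Oc1cc(CCCCC)c(C(=O)OCc2ccccc2)c(OC)c1
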